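**Retrosynthetic overview**

1. The strategy rests on the para-quinone ring of the target: its two OMe groups sit on C3 and C6, the only two ring carbons not bonded to an indole C3, and each is β to one carbonyl (C3 to C1=O, C6 to C4=O). Both C–OMe bonds are therefore cut back to C–H, giving 2,5-bis(indolyl)hydroquinone 11, by way of anodic oxidation in methanol with two conjugate additions of methanol.
2. Hydroquinone 11 comes from the stable quinone 12 by dithionite reduction. Quinone 12 is cut at the bond between quinone C5 and C3 of the 2-(tert-allyl)indole 6, which is formed by acid-promoted conjugate addition of 6 to indolylquinone 10.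
3. Quinone 10 comes from indole 7 and 1,4-benzoquinone 8. Indole 6 comes from a Madelung closure of amide 4, made from acid 1 and 2-methylaniline 2.
4. Ring order: the only ring built is the pyrrole ring of 6 (step 2). The quinone ring and the second indole are bought, and the key step closes no ring.

Key step: step 6

Remark: the two free ring carbons of 12 are not equivalent, so either may take the first methoxy group. Compounds 13 and 14 are drawn with it next to the unsubstituted indol-3-yl ring (the less hindered site); the other order converges on the same 15 and 16.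

**Step 1**
Reactants: 1 2,2-dimethylbut-3-enoic acid; 2 2-methylaniline
Product: 4 2,2-dimethyl-N-(2-methylphenyl)but-3-enamide, via 2,2-dimethylbut-3-enoyl chloride 3 (not isolated)
Conditions: (COCl)2, DMF (cat.), CH2Cl2, 0 °C to rt; then 2, Et3N, CH2Cl2, 0 °C to rt
Reagents that add atoms: none
Why: Acid chloride formation under Vilsmeier-type activation followed by N-acylation of the aniline should be clean, because the quaternary α-carbon excludes ketene formation and the vinyl group is inert.

**Step 2**
Reactants: 4 2,2-dimethyl-N-(2-methylphenyl)but-3-enamide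
Product: 6 2-(2-methylbut-3-en-2-yl)-1H-indole, via 2-(2-methylbut-3-en-2-yl)indolin-2-ol 5 (not isolated)
Conditions: n-BuLi (2.5 equiv), THF, −20 °C to rt; then H2O
Reagents that add atoms: none
Why: This is the Madelung indole synthesis in its organolithium form, in which the N,C-dilithiated amide closes onto its own carbonyl and the carbinolamine 5 loses water to aromatize; the acyl group has neither α- nor allylic hydrogens, so no competing deprotonation is available.

**Step 3**
Reactants: 7 1H-indole; 8 1,4-benzoquinone
Product: 10 2-(1H-indol-3-yl)-1,4-benzoquinone, via 2-(1H-indol-3-yl)benzene-1,4-diol 9 (not isolated)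
Conditions: 8 (2.2 equiv), InBr3 (10 mol %), CH2Cl2, rt
Reagents that add atoms: none
Why: Lewis acid-catalysed Friedel–Crafts-type conjugate addition of indole C3 to the quinone gives hydroquinone 9, which the second equivalent of 8 should oxidize by hydroquinone–quinone redox exchange; the excess of 8 also suppresses a second indole addition.

**Step 4**
Reactants: 6 2-(2-methylbut-3-en-2-yl)-1H-indole; 10 2-(1H-indol-3-yl)-1,4-benzoquinone
Product: 12 2-(1H-indol-3-yl)-5-[2-(2-methylbut-3-en-2-yl)-1H-indol-3-yl]cyclohexa-2,5-diene-1,4-dione, via bis(indolyl)hydroquinone 11 (not isolated)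
Conditions: 10 (2.2 equiv), H2SO4 (0.2 equiv), THF, 0 °C to rt, Ar
Reagents that add atoms: none
Why: Acid-promoted conjugate addition of the nucleophilic C3 of the 2-alkylindole should occur at C5 of 10, the carbon β to the carbonyl that is not deactivated by vinylogous-amide donation from the first indolyl group (hence the 2,5-pattern), and the second equivalent of 10 then oxidizes the electron-richer adduct 11 to the stable, easily purified quinone 12 by redox exchange.

**Step 5**
Reactants: 12 2-(1H-indol-3-yl)-5-[2-(2-methylbut-3-en-2-yl)-1H-indol-3-yl]cyclohexa-2,5-diene-1,4-dione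
Product: 11 2-(1H-indol-3-yl)-5-[2-(2-methylbut-3-en-2-yl)-1H-indol-3-yl]benzene-1,4-diol
Conditions: Na2S2O4, EtOAc/H2O, rt, Ar
Reagents that add atoms: none
Why: Dithionite reduction of a para-quinone to its hydroquinone is standard and leaves the indoles and the terminal alkene untouched; it should deliver the compound that passed through step 4 in solution, now pure, to be used at once under argon.

**Step 6**
Reactants: 11 2-(1H-indol-3-yl)-5-[2-(2-methylbut-3-en-2-yl)-1H-indol-3-yl]benzene-1,4-diol
Product: 16 2-(1H-indol-3-yl)-3,6-dimethoxy-5-[2-(2-methylbut-3-en-2-yl)-1H-indol-3-yl]cyclohexa-2,5-diene-1,4-dione, via bis(indolyl)quinone 12 (not isolated), via monomethoxyhydroquinone 13 (not isolated), via monomethoxyquinone 14 (not isolated), via dimethoxyhydroquinone 15 (not isolated)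
Conditions: undivided cell, graphite felt anode, Pt wire cathode, LiClO4 (0.1 M), NaOMe (0.2 equiv), MeOH, constant current, ca. 6–6.5 F/mol, rt, Ar; then air
Reagents that add atoms: methanol, CO
Why: Proposed new method: the anode takes two electrons from 11 (partly present as its phenoxide) to give quinone 12, methoxide (the NaOMe charge, maintained by hydrogen evolution at the cathode) adds to a free ring carbon β to one carbonyl, and the enolate tautomerizes to methoxyhydroquinone 13, which is oxidized at the anode or by 12 in solution to 14; the same addition and oxidation at the last C–H carbon give 15 and then 16, six electrons and three H2 per molecule. The closest known reaction type is the anodic oxidation of catechols and simple hydroquinones in methanol, where methanol adds to the electrogenerated quinone and the adduct is oxidized again (its chemical counterpart is the ZnCl2-promoted conversion of 1,4-benzoquinone into 2,5-dimethoxy-1,4-benzoquinone), but it has not been shown on a 2,5-diaryl or 2,5-bis(indolyl) hydroquinone, whose quinone is a weaker acceptor. No ring is closed and no stereocenter is formed. The step needs oxidation of the hydroquinone and not of the two N–H indoles, which the gap of several hundred millivolts between a hydroquinone or phenoxide and a 3-substituted indole should secure as long as the charge is stopped near 6 F/mol. It also needs C–O bond formation only at the two C–H ring carbons: addition at a carbonyl carbon or at an indole-bearing carbon cannot tautomerize to an aromatic hydroquinone and reverts, while each methoxy group lowers the potential of the next hydroquinone so the sequence runs forward. The large anode and small Pt cathode keep cathodic re-reduction of the quinones a minor, self-correcting drain on charge, and the closing exposure to air converts any residual 15 into 16.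

**Compound list**

1 | 2,2-dimethylbut-3-enoic acid | C=CC(C)(C)C(=O)O | starting material
2 | 2-methylaniline | Cc1ccccc1N | starting material
3 | 2,2-dimethylbut-3-enoyl chloride | C=CC(C)(C)C(=O)Cl | intermediate
4 | 2,2-dimethyl-N-(2-methylphenyl)but-3-enamide | C=CC(C)(C)C(=O)Nc1ccccc1C | intermediate
5 | 2-(2-methylbut-3-en-2-yl)-2,3-dihydro-1H-indol-2-ol (racemic, formed as its lithium salt) | C=CC(C)(C)C1(O)Cc2ccccc2N1 | intermediate
6 | 2-(2-methylbut-3-en-2-yl)-1H-indole | C=CC(C)(C)c1cc2ccccc2[nH]1 | intermediate
7 | 1H-indole | c1ccc2[nH]ccc2c1 | starting material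
8 | 1,4-benzoquinone | O=C1C=CC(=O)C=C1 | starting material
9 | 2-(1H-indol-3-yl)benzene-1,4-diol | Oc1ccc(O)c(-c2c[nH]c3ccccc23)c1 | intermediate
10 | 2-(1H-indol-3-yl)-1,4-benzoquinone | O=C1C=CC(=O)C(c2c[nH]c3ccccc23)=C1 | intermediate
11 | 2-(1H-indol-3-yl)-5-[2-(2-methylbut-3-en-2-yl)-1H-indol-3-yl]benzene-1,4-diol | C=CC(C)(C)c1[nH]c2ccccc2c1-c1cc(O)c(-c2c[nH]c3ccccc23)cc1O | intermediate
12 | 2-(1H-indol-3-yl)-5-[2-(2-methylbut-3-en-2-yl)-1H-indol-3-yl]cyclohexa-2,5-diene-1,4-dione | C=CC(C)(C)c1[nH]c2ccccc2c1C1=CC(=O)C(c2c[nH]c3ccccc23)=CC1=O | intermediate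
13 | 2-(1H-indol-3-yl)-3-methoxy-5-[2-(2-methylbut-3-en-2-yl)-1H-indol-3-yl]benzene-1,4-diol | C=CC(C)(C)c1[nH]c2ccccc2c1-c1cc(O)c(-c2c[nH]c3ccccc23)c(OC)c1O | intermediate
14 | 2-(1H-indol-3-yl)-3-methoxy-5-[2-(2-methylbut-3-en-2-yl)-1H-indol-3-yl]cyclohexa-2,5-diene-1,4-dione | C=CC(C)(C)c1[nH]c2ccccc2c1C1=CC(=O)C(c2c[nH]c3ccccc23)=C(OC)C1=O | intermediate
15 | 2-(1H-indol-3-yl)-3,6-dimethoxy-5-[2-(2-methylbut-3-en-2-yl)-1H-indol-3-yl]benzene-1,4-diol | C=CC(C)(C)c1[nH]c2ccccc2c1-c1c(OC)c(O)c(-c2c[nH]c3ccccc23)c(OC)c1O | intermediate
16 | 2-(1H-indol-3-yl)-3,6-dimethoxy-5-[2-(2-methylbut-3-en-2-yl)-1H-indol-3-yl]cyclohexa-2,5-diene-1,4-dione | C=CC(C)(C)c1[nH]c2ccccc2c1C1=C(OC)C(=O)C(c2c[nH]c3ccccc23)=C(OC)C1=O | target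

**Step count**

Total steps: 6. Longest linear sequence: 5 steps (steps 1, 2, 4, 5, 6).

**Steps most likely to fail**

1. Step 6 (proposed new method). Conjugate addition of methanol to the donor-substituted quinone may be too slow to keep pace with the electrolysis, and the indole rings may be oxidized or methoxylated once the hydroquinone is used up. Methoxide may also add at C2 of the unsubstituted indole in the vinylogous sense, and cathodic re-reduction may stall net conversion. The fallback uses the known chloride-for-hydroxide route and sets out from 7 and 6, returning to the route at 16.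
   - Indole 7 is added under acid (AcOH) to commercial 2,5-dichloro-1,4-benzoquinone to give 2,5-dichloro-3-(1H-indol-3-yl)benzene-1,4-diol F1.
   - DDQ oxidizes this to 2,5-dichloro-3-(1H-indol-3-yl)-1,4-benzoquinone F2.
   - Indole 6 is added under H2SO4 in THF to give 2,5-dichloro-3-(1H-indol-3-yl)-6-[2-(2-methylbut-3-en-2-yl)-1H-indol-3-yl]benzene-1,4-diol F3.
   - DDQ oxidizes this to 2,5-dichloro-3-(1H-indol-3-yl)-6-[2-(2-methylbut-3-en-2-yl)-1H-indol-3-yl]cyclohexa-2,5-diene-1,4-dione F4.
   - NaOH in aqueous MeOH at reflux replaces both chlorides by addition–elimination to give 2,5-dihydroxy-3-(1H-indol-3-yl)-6-[2-(2-methylbut-3-en-2-yl)-1H-indol-3-yl]cyclohexa-2,5-diene-1,4-dione F5.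
   - O-Methylation of the two acidic enol hydroxyls with TMSCHN2 in MeOH/toluene gives 16.

2. Step 4. Addition of the hindered indole to a quinone already deactivated by one indolyl donor may be slow, the 2,5-regiochemistry may erode, and the acid may degrade the tert-allyl group during a long reaction. The fallback inverts the order of C–C bond formation and sets out from 6, returning at 12.
   - Indole 6 is added to an excess of the fully electrophilic 8 (InBr3 cat., CH2Cl2), giving 2-[2-(2-methylbut-3-en-2-yl)-1H-indol-3-yl]benzene-1,4-diol F6.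
   - The excess 8 oxidizes this in the flask to 2-[2-(2-methylbut-3-en-2-yl)-1H-indol-3-yl]cyclohexa-2,5-diene-1,4-dione F7.
   - Unhindered indole 7 is then added to F7 in AcOH, and the mixture is brought fully to the quinone with DDQ, giving 12.

3. Step 2. Benzylic lithiation may be incomplete, or n-BuLi may attack the amide carbonyl, so that the ring closure stalls or the amide is cleaved. The fallback is a Fischer indole synthesis and sets out from 1, returning at 6.
   - Acid 1 is treated with MeLi (2.2 equiv, Et2O) to give 3,3-dimethylpent-4-en-2-one F8.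
   - Condensation with phenylhydrazine gives 3,3-dimethylpent-4-en-2-one phenylhydrazone F9.
   - Heating with ZnCl2 brings about the [3,3]-rearrangement and loss of ammonia; the quaternary α-carbon forces enehydrazine formation toward the methyl group, so only the 2-substituted indole 6 can form.

**Further compounds**

F1 | step 6 | 2,5-dichloro-3-(1H-indol-3-yl)benzene-1,4-diol | Oc1c(Cl)cc(O)c(Cl)c1-c1c[nH]c2ccccc12
F2 | step 6 | 2,5-dichloro-3-(1H-indol-3-yl)-1,4-benzoquinone | O=C1C(Cl)=CC(=O)C(Cl)=C1c1c[nH]c2ccccc12
F3 | step 6 | 2,5-dichloro-3-(1H-indol-3-yl)-6-[2-(2-methylbut-3-en-2-yl)-1H-indol-3-yl]benzene-1,4-diol | C=CC(C)(C)c1[nH]c2ccccc2c1-c1c(Cl)c(O)c(-c2c[nH]c3ccccc23)c(Cl)c1O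
F4 | step 6 | 2,5-dichloro-3-(1H-indol-3-yl)-6-[2-(2-methylbut-3-en-2-yl)-1H-indol-3-yl]cyclohexa-2,5-diene-1,4-dione | C=CC(C)(C)c1[nH]c2ccccc2c1C1=C(Cl)C(=O)C(c2c[nH]c3ccccc23)=C(Cl)C1=O
F5 | step 6 | 2,5-dihydroxy-3-(1H-indol-3-yl)-6-[2-(2-methylbut-3-en-2-yl)-1H-indol-3-yl]cyclohexa-2,5-diene-1,4-dione | C=CC(C)(C)c1[nH]c2ccccc2c1C1=C(O)C(=O)C(c2c[nH]c3ccccc23)=C(O)C1=O
F6 | step 4 | 2-[2-(2-methylbut-3-en-2-yl)-1H-indol-3-yl]benzene-1,4-diol | C=CC(C)(C)c1[nH]c2ccccc2c1-c1cc(O)ccc1O
F7 | step 4 | 2-[2-(2-methylbut-3-en-2-yl)-1H-indol-3-yl]cyclohexa-2,5-diene-1,4-dione | C=CC(C)(C)c1[nH]c2ccccc2c1C1=CC(=O)C=CC1=O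
F8 | step 2 | 3,3-dimethylpent-4-en-2-one | C=CC(C)(C)C(C)=O
F9 | step 2 | 3,3-dimethylpent-4-en-2-one phenylhydrazone | C=CC(C)(C)C(C)=NNc1ccccc1
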